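## The problem

Target 35 is a bisabolane triester in which a cyclohexane ring (C1–C6) is joined through the single bond C1–C7 to a five-carbon chain (C7–C11), C7 being the 1,1-disubstituted alkene carbon that carries the C14 methylene. The ring holds five contiguous stereocentres (1S,2R,3R,4S,5S): C7, the acetoxy oxygen on C2, the angeloyloxy oxygen on C3 and the oxirane oxygen on C4/C5 share one face, and the fully substituted C4 turns its methyl group to the other. Inside the ring the centres can steer one another (C3 directs C1 and C2, the C1–C3 triad directs C4, C5 is relayed stereospecifically), whereas C8 (S, allylic ester) and C10 (S, trisubstituted oxirane) are insulated from the ring by the sp2 carbon C7 and need reagent control. Three esters of two kinds sit on neighbouring oxygens: the cis-vicinal O2/O3 pair invites acyl migration, and angelates isomerise to tiglates under basic or nucleophilic acylation conditions. The tertiary C4 epoxide is acid-labile, the side-chain epoxide is opened by a free C8 hydroxyl, and the allylic ester and two alkenes exclude hydrogenolysis and strong nucleophiles late in the route. The feature that makes the key step possible is the run C3(O)–C4(O)(CH3)–C5(O)–C6H2–C1–C7, which is the pattern of C3, C4, C5, C6, C1 and the carboxyl carbon of (−)-shikimic acid 1. Because O5 of 1 is trans to O3 whereas the oxirane oxygen is cis to it, the C5 oxygen can leave while an alkoxide on C4, made by methyl addition to a C4 ketone, closes the ring.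

## Retrosynthesis

**35 ⇒ 34 (the two C–O bonds of the 10,11-epoxide).** This epoxide is cut first, so it is made last. Made earlier, it would be opened by a free C8 hydroxyl in a 5-exo ring closure and would have to survive chromium, fluoride and acylation chemistry. In 34 the C10=C11 bond is the only electron-rich alkene, since C7=C14 is 1,1-disubstituted next to an ester and the angelate double bonds are electron-poor. Precursor 34 has one stereocentre and one labile group less. The forward reaction must set 10S by reagent control and spare three esters and the ring epoxide.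

**34 ⇒ 33 ⇒ 32 ⇒ 29 + 30 (acyl–oxygen bonds at O2, O3 and O8).** The two angelates are cut together and the acetate separately, so that diol 29 takes up two equivalents of angelic acid 30 in one operation. This requires O2 and O3 to be told apart earlier, as the naphthylmethyl ether and the silyl ether of 28. Putting the acetate on last means the only free hydroxyl next to an ester (in 33) is created under neutral oxidative conditions and sits beside a hindered angelate that migrates slowly. The reverse order would place a free O3 beside an acetate under basic acylation conditions. Diol 29 carries no base-sensitive ester. The forward step must transfer both acyl groups from 30 without Z to E isomerisation.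

**29 ⇒ 28 ⇒ 27 ⇒ 26 ⇒ 22 + 24 (the C7–C8 bond).** Cutting next to the alkene divides the molecule into the ring enol triflate 22 and the six-carbon aldehyde 24, which comes from alcohol 23. A cut at C8–C9 would need a linear, enantioselective prenylation at C8. A C8 nucleophile added to a C7 acyl group would need a configurationally defined α-alkoxy carbanion and a later methylenation. The chromium–nickel coupling tolerates the epoxide and the ethers. The ring cannot control C8, so the coupling product 26 is oxidised to enone 27 and reduced under catalyst control to 28.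

**22 ⇒ 20 ⇒ 19 ⇒ 18 ⇒ 17 ⇒ 16 (the C7–C14 bond and the oxidation level of C7).** C14 is added as a methyl nucleophile to aldehyde 18, and kinetic enolisation of methyl ketone 20 then fixes the alkene at C7=C14. Carrying C7 as a silyl-protected CH2OH up to 16 keeps the carboxyl carbon of 1 inert through the key step. The forward steps must avoid enolisation toward C1, which would epimerise it or expel the C2 ether.

**16 ⇒ 14 (the C4–CH3 bond and the C5–O bond of the oxirane; key step).** Both bonds are cut at once. A stepwise alternative (alkene, then epoxidation) would have to deliver oxygen to the more hindered face. The precursor 14 has no quaternary centre and one ring less, and its C5 configuration is that of 1. The forward reaction has to bring the methyl group in on the lower face, cis to the leaving group, and must not enolise the ketone.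

**14 ⇒ 13 ⇒ 12 ⇒ 11 (functional group changes at C4 and C5).** The ketone comes from the C4 alcohol, the mesylate from the less hindered C5 alcohol, and the diol from the butane-2,3-diacetal 11. The acetal is the device that distinguishes the trans 4,5-diol from O3 at the start. Its acidic removal dictates that all other protecting groups in 11 be acid-tolerant.

**11 ⇒ 10 ⇒ 9 ⇒ 8 ⇒ 6 (the C2–O bond and the C1–H bond).** Hydroboration of alkene 6 anti to O3 puts hydrogen on the lower face of C1, which is the target configuration, but leaves O2 trans to its neighbours in 8. Oxidation to 9 and hydride delivery from the open lower face give the all-cis alcohol 10. A directed epoxidation with reductive opening would be shorter but regiochemically unsafe at a tertiary carbon flanked by oxygen.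

**6 ⇒ 5 ⇒ 4 ⇒ 3 ⇒ 1 (protecting groups and ester reduction).** Esterification and diacetal formation, silylation of O3, reduction of the ester and silylation of O7 lead back to 1. Compound 1 supplies C3 and C5 directly and O4, C6, C1 and C7 as atoms.

## Roads not taken

Alternative 1: The cut is the ring bond C1–C6 together with the whole fold of the chain. (2E,6E)-Farnesyl diphosphate A1 would be ionised and cyclised by an (S)-β-bisabolene synthase to (S)-β-bisabolene A2. A2 already holds all fifteen carbons, the C1 stereocentre and the C7=C14 methylene. On carbon–carbon bond economy this road is better than the chosen plan: one step against about twenty-five. Its weak point is everything after A2. Five oxygens (on C2, C3, C8 and in two epoxides) must be placed on a hydrocarbon whose three alkenes and many allylic positions differ only slightly. C2 is not allylic at all. C3 competes with C6 and the C4 methyl group, and C8 competes with C1–H and C9. The ring alkene would have to be epoxidised cis to oxygens that are not yet there. Only further tailoring enzymes could do this, and none can be planned from structure. Against the brevity of A2 the chosen plan sets that O3 and the C5 oxygen come in with 1 in the right absolute sense, and that each later oxygen enters at a position activated for that reaction.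

Alternative 2: The cut is C1–C7. The bromoacetal A3, in which the 2-bromo-1-ethoxyethyl tether sits on O2 of the ring dienol, would give a C7 radical with Bu3SnH and AIBN. This radical adds to the diene terminus C1 in a 5-exo closure, and hydrogen transfer to the allyl radical leaves the C4=C5 alkene in the cis-fused bicyclic acetal A4. The ring fusion forces C7 cis to O2 in the bond-forming step itself. The chosen plan reaches that relationship only through hydroboration, oxidation and reduction. The surviving C4=C5 alkene next to O3 would allow a hydroxyl-directed epoxidation cis to O3, which is more predictable than the facial selectivity on which step 12 depends. In these two respects this road is as good or better. Its weak points are these: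
- C7 arrives as a methylene and the acetal carbon as C8 at the aldehyde level, so C14 needs an α-methylenation and C9–C11 a linear prenylation that must also set C8.
- The allyl radical can take up hydrogen at C4 as well as at C6.
- A3 is a cyclohexadiene one elimination away from an arene, and the two cis oxygens it carries must be differentiated before the tether is attached.
- Stoichiometric tin is required.

The chosen plan sets against it that C7 is attached from the start at an adjustable oxidation level, that O2 and O3 are differentiated by the order in which they appear, and that C5 and the quaternary C4 are fixed without a regiochemical question.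

Alternative 3: The cut is C2–C3 and C1–C6. Thermal Diels–Alder reaction of the silyloxy diene A5 with the (5R)-menthyloxybutenolide A6 would give the cis-fused lactone acetal A7. In A7 the auxiliary has set C1, C2 and C3 all-cis in one step, C7 is an acetal carbon at the aldehyde level, and the C4=C5 alkene with its methyl group is in place. The road is convergent. In reaching the C1–C3 relationship in one step it is clearly better than the chosen plan, which gets there only at step 7. Its weak point for this target is that C2 carries the lactone carbonyl carbon, not oxygen. A carbon has to be excised, for example by turning the lactone carbonyl of A7 into an acetyl group and applying Baeyer–Villiger oxidation. That would at least deliver the C2 acetate with retention, but the peracid would also attack the alkene, and C1 next to the masked aldehyde is epimerisable. The endo and regiochemical course of a thermal reaction between a trisubstituted diene and a moderately reactive butenolide is less assured than the auxiliary's face control. The epoxide would still need a directed oxidation once O3 is unmasked. Against the brevity of A7 the chosen plan sets that it removes no carbon, takes the ring's absolute configuration from an inexpensive pool compound, and creates C4 and the oxirane in one stereospecific operation.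

Key step: step 12

Remark on the chemistry: atoms are numbered as in 35 (ring C1–C6, chain C7–C11, methylene C14); "upper face" is the ring face that carries C7, O2 and O3; the SMILES of 35 is read as 1S,2R,3R,4S,5S,8S,10S with both 2-methylbut-2-enoates Z; TIPS = triisopropylsilyl, TBDPS = tert-butyldiphenylsilyl, NAP = 2-naphthylmethyl, BDA = butane-2,3-diacetal (2,3-dimethoxybutane-2,3-diyl), Ms = methanesulfonyl, Tf = trifluoromethanesulfonyl.

## Route

Step 1
Reactants: 1 (−)-shikimic acid
Product: 3 methyl shikimate 4,5-BDA acetal (C3–OH free), via methyl shikimate 2 (not isolated)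
Conditions: butane-2,3-dione, HC(OMe)3, camphorsulfonic acid (cat.), MeOH, reflux
Reagents that add atoms: methanol, CO; butane-2,3-dione, CC(=O)C(C)=O; trimethyl orthoformate, COC(OC)OC
Why: Fischer esterification gives 2, and acid-catalysed butane-2,3-diacetal formation (methoxy groups supplied by the orthoformate–methanol pair) then engages only the trans-diequatorial 4,5-diol, because only there can the trans-fused dioxane place both methoxy groups axial (double anomeric stabilisation); the allylic C3 hydroxyl stays free.

Step 2
Reactants: 3 methyl shikimate 4,5-BDA acetal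
Product: 4 O3-TIPS ether of 3
Conditions: TIPSOTf, 2,6-lutidine, CH2Cl2, 0 °C
Reagents that add atoms: triisopropylsilyl trifluoromethanesulfonate, CC(C)[Si](C(C)C)(C(C)C)OS(=O)(=O)C(F)(F)F
Why: Silylation of the secondary allylic alcohol with the silyl triflate; TIPS resists the later acid step, does not migrate to a neighbouring alkoxide and shields the upper face at C2 and C4.

Step 3
Reactants: 4 O3-TIPS ester
Product: 5 allylic alcohol (C7 as CH2OH)
Conditions: iBu2AlH (2.5 equiv), CH2Cl2, −78 °C; aq. KNaC4H4O6
Reagents that add atoms: none
Why: 1,2-Reduction of the conjugated ester by the aluminium hydride gives the allylic alcohol; acetal and silyl ether are inert.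

Step 4
Reactants: 5 allylic alcohol
Product: 6 O7-TBDPS ether
Conditions: TBDPSCl, imidazole, CH2Cl2, 0 °C to rt
Reagents that add atoms: tert-butyl(chloro)diphenylsilane, CC(C)(C)[Si](Cl)(c1ccccc1)c1ccccc1
Why: Silylation of the primary alcohol; a primary TBDPS ether tolerates aqueous acid and is later cleaved by fluoride ahead of the hindered secondary TIPS ether.

Step 5
Reactants: 6 O7-TBDPS alkene
Product: 8 C2 alcohol with hydroxyl on the lower face, via C2 alkylborane 7 (not isolated)
Conditions: BH3·THF, THF, 0 °C to rt; then NaOH, H2O2, 0 °C
Reagents that add atoms: hydrogen peroxide, OO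
Why: Hydroboration–oxidation: boron adds to the less substituted C2 and hydrogen to C1, syn and from the lower face, anti to the pseudoaxial C3 silyloxy group, so C1 gets its target configuration (C7 up) while O2 first appears on the lower face; the C–B bond is oxidised with retention.

Step 6
Reactants: 8 C2 alcohol (lower face)
Product: 9 C2 ketone
Conditions: Dess–Martin periodinane, NaHCO3, CH2Cl2, 0 °C to rt
Reagents that add atoms: none
Why: Dess–Martin oxidation under buffered conditions; in the acetal-locked chair both α-hydrogens (C1, C3) are equatorial and poorly aligned for enolisation, so C1 is not epimerised and no β-alkoxide is expelled.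

Step 7
Reactants: 9 C2 ketone
Product: 10 C2 alcohol with hydroxyl on the upper face (C7, O2, O3 all cis)
Conditions: NaBH4, CeCl3·7H2O, MeOH–THF, −78 to −40 °C
Reagents that add atoms: none
Why: Luche reduction: in the chair locked by the trans-fused acetal the C1 and C3 substituents are both axial on the upper face, so hydride attacks axially from the open lower face, anti to the axial C3–O bond, and gives the equatorial C2 alcohol cis to both neighbours (2R).

Step 8
Reactants: 10 all-cis C2 alcohol
Product: 11 O2-NAP ether
Conditions: NaH, 2-(bromomethyl)naphthalene, Bu4NI (cat.), THF–DMF, 0 °C to rt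
Reagents that add atoms: 2-(bromomethyl)naphthalene, BrCc1ccc2ccccc2c1
Why: Williamson etherification of the equatorial alkoxide; the NAP ether withstands acid, fluoride and organometallic reagents and can be removed at the end with DDQ under neutral conditions, and the TIPS group on O3 does not migrate to the C2 alkoxide.

Step 9
Reactants: 11 fully protected BDA acetal
Product: 12 4,5-diol
Conditions: CF3CO2H–H2O (9:1), CH2Cl2, 0 °C, 10 min
Reagents that add atoms: none
Why: Acid hydrolysis of the bis-methyl ketal (butane-2,3-diacetal cleavage) should be complete within minutes, whereas the secondary TIPS ether, the primary TBDPS ether and the NAP ether are the acid-tolerant members of their classes; no stereocentre is touched.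

Step 10
Reactants: 12 4,5-diol
Product: 13 C5 mesylate (C4–OH free)
Conditions: MsCl (1.1 equiv), pyridine, CH2Cl2, −20 to 0 °C
Reagents that add atoms: methanesulfonyl chloride, CS(=O)(=O)Cl
Why: Regioselective sulfonylation: O5 adjoins the C6 methylene, whereas O4 is flanked by C5 and by the cis C3 triisopropylsilyloxy group; pyridine is too weak a base to close the trans hydroxy mesylate.

Step 11
Reactants: 13 C5 mesylate
Product: 14 C4 ketone C5 mesylate
Conditions: Dess–Martin periodinane, NaHCO3, CH2Cl2, rt
Reagents that add atoms: none
Why: Dess–Martin oxidation of the hindered C4 alcohol gives the α-mesyloxy ketone without an amine base that could enolise it and expel the C2 ether; C3 and C5 keep their configuration.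

Step 12
Reactants: 14 C4 ketone C5 mesylate
Product: 16 C4-methyl C4,C5-epoxide, via dichlorocerium C4-alkoxide 15 (not isolated)
Conditions: MeLi, CeCl3 (anhydrous), THF, −78 °C; then −78 to 23 °C
Reagents that add atoms: methyllithium, C[Li]
Why: Methylcerium dichloride, formed from MeLi and CeCl3, adds to the C4 carbonyl of 14 to give the tertiary alkoxide 15, which displaces the neighbouring C5 mesylate with inversion and closes the oxirane; the closest known reaction type is the addition of an organometallic reagent to an α-sulfonyloxy or α-halo ketone with closure of the alkoxide to an epoxide, applied here to a new substrate. The ring closes in the 3-exo-tet mode, which needs the C4–O and C5–OMs bonds anti-periplanar (trans-diaxial). C4 is set by the face of methyl attack: in the chair with the C1 and C3 substituents equatorial, the axial trajectory on the upper face is blocked by the syn-axial C2 naphthylmethoxy group, so the aggregated cerium reagent enters equatorially from the lower face and the alkoxide is already trans-diaxial to the mesylate. In the other chair (mesylate equatorial) attack is axial from the lower face, anti to the axial C3–O bond (Felkin–Anh), and a ring flip precedes closure, so both conformers lead to the same C4 configuration with oxygen on the upper face. C5 is not created but inverted stereospecifically, which is why the O5 of shikimic acid, trans to O3, is needed. The step requires addition to win over enolisation toward C3 (which would expel the C2 ether) or toward C5, and the low basicity and high oxophilicity of the cerium reagent at −78 °C secure this. It also requires methyl to enter cis to the mesylate, against the usual preference of α-hetero-substituted cyclohexanones for attack anti to an axial leaving group; the three upper-face substituents on C1, C2 and C3 are the element that overrides it. The silyl ether on O3 does not chelate, so no metal-directed delivery on the upper face is expected.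

Step 13
Reactants: 16 epoxide with O7-TBDPS
Product: 17 C7 primary alcohol
Conditions: Bu4NF (1.1 equiv), AcOH (1.1 equiv), THF, 0 °C
Reagents that add atoms: none
Why: Fluoride-mediated desilylation: a primary TBDPS ether is cleaved far faster than the hindered secondary TIPS ether, and buffering with acetic acid protects the epoxide from alkoxide chemistry.

Step 14
Reactants: 17 C7 primary alcohol
Product: 18 C7 aldehyde
Conditions: Dess–Martin periodinane, NaHCO3, CH2Cl2, 0 °C
Reagents that add atoms: none
Why: Dess–Martin oxidation to the aldehyde under neutral conditions avoids epimerisation at C1 and β-elimination of the C2 ether; the aldehyde is used without storage.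

Step 15
Reactants: 18 C7 aldehyde
Product: 19 C7 secondary alcohol (both C7 epimers)
Conditions: MeMgBr, THF, −78 °C
Reagents that add atoms: methylmagnesium bromide, C[Mg]Br
Why: Grignard addition to the aldehyde is much faster than attack on the trisubstituted epoxide at −78 °C; the C7 carbinol centre forms as a mixture, which is irrelevant because it is oxidised next.

Step 16
Reactants: 19 C7 secondary alcohol
Product: 20 C7 methyl ketone
Conditions: Dess–Martin periodinane, NaHCO3, CH2Cl2, rt
Reagents that add atoms: none
Why: Dess–Martin oxidation of both C7 epimers converges on one methyl ketone, which holds the C14–C7–C1 frame of the target.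

Step 17
Reactants: 20 C7 methyl ketone
Product: 22 enol triflate (C7=C14), via potassium enolate 21 (not isolated)
Conditions: KN(SiMe3)2, THF, −78 °C; PhNTf2, −78 to 0 °C
Reagents that add atoms: N-phenylbis(trifluoromethanesulfonimide), O=S(=O)(N(c1ccccc1)S(=O)(=O)C(F)(F)F)C(F)(F)F
Why: Kinetic deprotonation by the bulky amide base occurs at the unhindered methyl group (C14) rather than at the tertiary C1–H, and O-sulfonylation of enolate 21 gives the 1,1-disubstituted enol triflate; avoiding C1 deprotonation also avoids expulsion of the C2 ether.

Step 18
Reactants: 23 4-methylpent-3-en-1-ol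
Product: 24 4-methylpent-3-enal
Conditions: Dess–Martin periodinane, NaHCO3, CH2Cl2, 0 °C; filtered solution used at once
Reagents that add atoms: none
Why: Dess–Martin oxidation of the homoallylic alcohol under buffered conditions gives the β,γ-unsaturated aldehyde without migration of the double bond into conjugation.

Step 19
Reactants: 22 enol triflate; 24 4-methylpent-3-enal
Product: 26 C8 allylic alcohol (both C8 epimers), via alkenylchromium dichloride 25 (not isolated)
Conditions: CrCl2 (4 equiv), NiCl2 (2 mol %), DMF, rt
Reagents that add atoms: none
Why: Nozaki–Hiyama–Kishi coupling: nickel inserts into the C–OTf bond, transmetalation gives alkenylchromium 25, and this adds chemoselectively to the aldehyde in the presence of epoxide, silyl and naphthylmethyl ethers; C8 forms without control and is corrected in the next two steps.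

Step 20
Reactants: 26 C8 allylic alcohol
Product: 27 C8 enone
Conditions: Dess–Martin periodinane, NaHCO3, CH2Cl2, 0 °C
Reagents that add atoms: none
Why: Dess–Martin oxidation of the epimer mixture gives a single cross-conjugated enone under non-basic conditions that should keep the skipped C10=C11 bond and the C7=C14 bond in place.

Step 21
Reactants: 27 C8 enone
Product: 28 (8S)-allylic alcohol
Conditions: (R)-2-methyl-CBS-oxazaborolidine (0.3 equiv), catecholborane, toluene, −78 °C
Reagents that add atoms: none
Why: Corey–Bakshi–Shibata reduction: with the α-branched alkenyl group as the large and the C9 methylene as the small substituent, the (R)-oxazaborolidine delivers hydride to the face that gives the 8S alcohol (reagent control); catecholborane at −78 °C does not hydroborate the alkenes.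

Step 22
Reactants: 28 (8S)-allylic alcohol
Product: 29 C3,C8-diol
Conditions: Bu4NF, THF, rt
Reagents that add atoms: none
Why: Fluoride cleavage of the secondary TIPS ether frees O3 while no ester is yet present, so the basicity of the reagent is harmless; the C3 alkoxide is cis to the epoxide oxygen and cannot open it.

Step 23
Reactants: 29 C3,C8-diol; 30 angelic acid (2.5 equiv of which two are incorporated)
Product: 32 C3,C8-bis-angelate with O2-NAP, via angelic 2,4,6-trichlorobenzoic anhydride 31 (not isolated)
Conditions: 30 (2.5 equiv), 2,4,6-trichlorobenzoyl chloride (2.5 equiv), Et3N, toluene, rt; then 29, 70 °C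
Reagents that add atoms: angelic acid (second equivalent), C/C=C(/C)C(O)=O
Why: Twofold Yamaguchi esterification: the excess of mixed anhydride 31 acylates first the allylic C8 hydroxyl and then the more hindered C3 hydroxyl on warming, so each hydroxyl takes up one molecule of angelic acid; no nucleophilic catalyst is present, conditions under which the Z-configured 2-methylbut-2-enoyl group is transferred without isomerisation to the tiglate.

Step 24
Reactants: 32 bis-angelate with O2-NAP
Product: 33 C2 alcohol
Conditions: DDQ, CH2Cl2–pH 7 phosphate buffer, rt
Reagents that add atoms: none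
Why: Oxidative cleavage of the naphthylmethyl ether by DDQ (hydride abstraction, then hydrolysis of the oxocarbenium ion) under buffered neutral conditions frees O2 without acyl migration from O3 and without touching esters, alkenes or the epoxide.

Step 25
Reactants: 33 C2 alcohol
Product: 34 C2 acetate (10,11-alkene)
Conditions: Ac2O, pyridine, 4-(dimethylamino)pyridine (cat.), CH2Cl2, 0 °C to rt
Reagents that add atoms: acetic anhydride, CC(=O)OC(C)=O
Why: Catalysed acetylation of the hindered axial C2 hydroxyl; acetylation should outrun migration of the hindered angeloyl group from O3, which would in any case be uphill toward the axial position.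

Step 26
Reactants: 34 C2 acetate (10,11-alkene)
Product: 35 target CNP0118696.1
Conditions: ent-Shi ketone (L-fructose series, 0.3 equiv), KHSO5 (as 2KHSO5·KHSO4·K2SO4), K2CO3, Bu4NHSO4, MeCN–CH2(OMe)2–aq. Na2B4O7 buffer, 0 °C
Reagents that add atoms: potassium peroxymonosulfate, [K+].[O-]S(=O)(=O)OO
Why: Shi epoxidation: the chiral dioxirane formed from the ketone and KHSO5 attacks the only electron-rich alkene (trisubstituted C10=C11) through a spiro transition state; the ketone of the L-fructose series is the enantiomer expected to give the 10S epoxide of a 2-methylalk-2-ene, and the 1,1-disubstituted C7=C14 bond and the angelate double bonds react far more slowly.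

## Compound list

1 | (−)-shikimic acid, (3R,4S,5R)-3,4,5-trihydroxycyclohex-1-ene-1-carboxylic acid | OC(=O)C1=C[C@@H](O)[C@@H](O)[C@H](O)C1 | starting material
2 | methyl shikimate | COC(=O)C1=C[C@@H](O)[C@@H](O)[C@H](O)C1 | intermediate
3 | methyl shikimate 4,5-BDA acetal: O4 and O5 bridged by 2,3-dimethoxybutane-2,3-diyl (trans-fused dioxane, acetal carbons S,S, methoxy groups axial), C3–OH free | COC(=O)C1=C[C@@H](O)[C@H]2O[C@](C)(OC)[C@@](C)(OC)O[C@@H]2C1 | intermediate
4 | O3-TIPS ether of 3 | COC(=O)C1=C[C@@H](O[Si](C(C)C)(C(C)C)C(C)C)[C@H]2O[C@](C)(OC)[C@@](C)(OC)O[C@@H]2C1 | intermediate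
5 | allylic alcohol: ester of 4 reduced to C7H2OH | OCC1=C[C@@H](O[Si](C(C)C)(C(C)C)C(C)C)[C@H]2O[C@](C)(OC)[C@@](C)(OC)O[C@@H]2C1 | intermediate
6 | O7-TBDPS ether of 5 | CC(C)(C)[Si](OCC1=C[C@@H](O[Si](C(C)C)(C(C)C)C(C)C)[C@H]2O[C@](C)(OC)[C@@](C)(OC)O[C@@H]2C1)(c3ccccc3)c4ccccc4 | intermediate
7 | C2 alkylborane: BH2 on the lower face of C2, H on the lower face of C1, C7 on the upper face | CC(C)(C)[Si](OC[C@H]1[C@H](B)[C@@H](O[Si](C(C)C)(C(C)C)C(C)C)[C@H]2O[C@](C)(OC)[C@@](C)(OC)O[C@@H]2C1)(c3ccccc3)c4ccccc4 | intermediate
8 | C2 alcohol, hydroxyl on the lower face (trans to C7 and O3) | CC(C)(C)[Si](OC[C@H]1[C@H](O)[C@@H](O[Si](C(C)C)(C(C)C)C(C)C)[C@H]2O[C@](C)(OC)[C@@](C)(OC)O[C@@H]2C1)(c3ccccc3)c4ccccc4 | intermediate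
9 | C2 ketone | CC(C)(C)[Si](OC[C@H]1C(=O)[C@@H](O[Si](C(C)C)(C(C)C)C(C)C)[C@H]2O[C@](C)(OC)[C@@](C)(OC)O[C@@H]2C1)(c3ccccc3)c4ccccc4 | intermediate
10 | C2 alcohol, hydroxyl on the upper face (C7, O2, O3 all cis) | CC(C)(C)[Si](OC[C@H]1[C@@H](O)[C@@H](O[Si](C(C)C)(C(C)C)C(C)C)[C@H]2O[C@](C)(OC)[C@@](C)(OC)O[C@@H]2C1)(c3ccccc3)c4ccccc4 | intermediate
11 | O2-NAP ether of 10 | CC(C)(C)[Si](OC[C@H]1[C@@H](OCc2ccc3ccccc3c2)[C@@H](O[Si](C(C)C)(C(C)C)C(C)C)[C@H]2O[C@](C)(OC)[C@@](C)(OC)O[C@@H]2C1)(c3ccccc3)c4ccccc4 | intermediate
12 | 4,5-diol (C4–OH upper face, C5–OH lower face; O7 TBDPS, O2 NAP, O3 TIPS) | CC(C)(C)[Si](OC[C@@H]1C[C@@H](O)[C@H](O)[C@H](O[Si](C(C)C)(C(C)C)C(C)C)[C@@H]1OCc2ccc3ccccc3c2)(c4ccccc4)c5ccccc5 | intermediate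
13 | C5 mesylate of 12 (C4–OH free) | CC(C)(C)[Si](OC[C@@H]1C[C@@H](OS(C)(=O)=O)[C@H](O)[C@H](O[Si](C(C)C)(C(C)C)C(C)C)[C@@H]1OCc2ccc3ccccc3c2)(c4ccccc4)c5ccccc5 | intermediate
14 | C4 ketone C5 mesylate (precursor of the key step) | CC(C)(C)[Si](OC[C@@H]1C[C@@H](OS(C)(=O)=O)C(=O)[C@H](O[Si](C(C)C)(C(C)C)C(C)C)[C@@H]1OCc2ccc3ccccc3c2)(c4ccccc4)c5ccccc5 | intermediate
15 | dichlorocerium C4-alkoxide: C4 carries CH3 (lower face) and O–CeCl2 (upper face), C5 mesylate on the lower face | CC(C)(C)[Si](OC[C@@H]1C[C@@H](OS(C)(=O)=O)[C@](C)(O[Ce](Cl)Cl)[C@H](O[Si](C(C)C)(C(C)C)C(C)C)[C@@H]1OCc2ccc3ccccc3c2)(c4ccccc4)c5ccccc5 | intermediate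
16 | C4-methyl C4,C5-epoxide, oxirane oxygen on the upper face (product of the key step) | CC(C)(C)[Si](OC[C@@H]1C[C@@H]2O[C@]2(C)[C@H](O[Si](C(C)C)(C(C)C)C(C)C)[C@@H]1OCc3ccc4ccccc4c3)(c5ccccc5)c6ccccc6 | intermediate
17 | C7 primary alcohol | OC[C@@H]1C[C@@H]2O[C@]2(C)[C@H](O[Si](C(C)C)(C(C)C)C(C)C)[C@@H]1OCc3ccc4ccccc4c3 | intermediate
18 | C7 aldehyde | O=C[C@@H]1C[C@@H]2O[C@]2(C)[C@H](O[Si](C(C)C)(C(C)C)C(C)C)[C@@H]1OCc3ccc4ccccc4c3 | intermediate
19 | C7 secondary alcohol (1-hydroxyethyl on C1, both C7 epimers) | CC(O)[C@@H]1C[C@@H]2O[C@]2(C)[C@H](O[Si](C(C)C)(C(C)C)C(C)C)[C@@H]1OCc3ccc4ccccc4c3 | intermediate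
20 | C7 methyl ketone (acetyl on C1) | CC(=O)[C@@H]1C[C@@H]2O[C@]2(C)[C@H](O[Si](C(C)C)(C(C)C)C(C)C)[C@@H]1OCc3ccc4ccccc4c3 | intermediate
21 | potassium enolate of 20 (C7=C14) | [K+].[O-]C(=C)[C@@H]1C[C@@H]2O[C@]2(C)[C@H](O[Si](C(C)C)(C(C)C)C(C)C)[C@@H]1OCc3ccc4ccccc4c3 | intermediate
22 | enol triflate: C1 carries C(OTf)=CH2 | C=C(OS(=O)(=O)C(F)(F)F)[C@@H]1C[C@@H]2O[C@]2(C)[C@H](O[Si](C(C)C)(C(C)C)C(C)C)[C@@H]1OCc3ccc4ccccc4c3 | intermediate
23 | 4-methylpent-3-en-1-ol | CC(C)=CCCO | starting material
24 | 4-methylpent-3-enal | CC(C)=CCC=O | intermediate
25 | alkenylchromium dichloride (trivalent chromium): C1 carries C(CrCl2)=CH2 | C=C([Cr](Cl)Cl)[C@@H]1C[C@@H]2O[C@]2(C)[C@H](O[Si](C(C)C)(C(C)C)C(C)C)[C@@H]1OCc3ccc4ccccc4c3 | intermediate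
26 | C8 allylic alcohol, both C8 epimers (complete carbon skeleton) | C=C(C(O)CC=C(C)C)[C@@H]1C[C@@H]2O[C@]2(C)[C@H](O[Si](C(C)C)(C(C)C)C(C)C)[C@@H]1OCc3ccc4ccccc4c3 | intermediate
27 | C8 enone | C=C(C(=O)CC=C(C)C)[C@@H]1C[C@@H]2O[C@]2(C)[C@H](O[Si](C(C)C)(C(C)C)C(C)C)[C@@H]1OCc3ccc4ccccc4c3 | intermediate
28 | (8S)-allylic alcohol | C=C([C@H](CC=C(C)C)O)[C@@H]1C[C@@H]2O[C@]2(C)[C@H](O[Si](C(C)C)(C(C)C)C(C)C)[C@@H]1OCc3ccc4ccccc4c3 | intermediate
29 | C3,C8-diol (O2 still NAP) | C=C([C@H](CC=C(C)C)O)[C@@H]1C[C@@H]2O[C@]2(C)[C@H](O)[C@@H]1OCc3ccc4ccccc4c3 | intermediate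
30 | angelic acid, (Z)-2-methylbut-2-enoic acid | C/C=C(/C)C(O)=O | starting material
31 | angelic 2,4,6-trichlorobenzoic anhydride | C/C=C(/C)C(=O)OC(=O)c1c(Cl)cc(Cl)cc1Cl | intermediate
32 | C3,C8-bis-angelate, O2-NAP ether | C=C([C@H](CC=C(C)C)OC(=O)/C(C)=C\C)[C@@H]1C[C@@H]2O[C@]2(C)[C@H](OC(=O)/C(C)=C\C)[C@@H]1OCc3ccc4ccccc4c3 | intermediate
33 | C2 alcohol, C3,C8-bis-angelate | C=C([C@H](CC=C(C)C)OC(=O)/C(C)=C\C)[C@@H]1C[C@@H]2O[C@]2(C)[C@H](OC(=O)/C(C)=C\C)[C@@H]1O | intermediate
34 | C2 acetate, C3,C8-bis-angelate with C10=C11 alkene (10,11-deoxy target) | C=C([C@H](CC=C(C)C)OC(=O)/C(C)=C\C)[C@@H]1C[C@@H]2O[C@]2(C)[C@H](OC(=O)/C(C)=C\C)[C@@H]1OC(C)=O | intermediate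
35 | CNP0118696.1 (1S,2R,3R,4S,5S,8S,10S) | C=C([C@H](C[C@@H]1OC1(C)C)OC(=O)/C(C)=C\C)[C@@H]1C[C@@H]2O[C@]2(C)[C@H](OC(=O)/C(C)=C\C)[C@@H]1OC(C)=O | target

## Step count and least certain steps

Total: 26 steps. Longest linear sequence: 25 steps from 1 (steps 1–17 and 19–26); step 18 prepares aldehyde 24.

**Step 12 (key step).** The most likely failure is poor facial selectivity. The methyl group may enter on the upper face, anti to an axial mesylate (the polar preference of α-hetero-substituted cyclohexanones). That would give a hydroxy mesylate with oxygen and leaving group cis, which cannot close. Enolisation with loss of the C2 ether is a second, smaller risk. The fallback replaces carbonyl addition by a hydroxyl-directed epoxidation of an alkene and sets out from 14: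
- SmI2 (THF–MeOH, −78 °C) removes the α-mesyloxy group to give the C5-deoxy ketone F1.
- Kinetic enolisation toward the C5 methylene (KN(SiMe3)2, PhNTf2) gives the C4 enol triflate F2.
- Me2CuLi replaces the triflate by methyl to give the C4-methyl C4=C5 alkene F3.
- Bu4NF–AcOH frees the primary hydroxyl to give the C7 alcohol alkene F4.
- VO(acac)2 with t-BuOOH then delivers oxygen from the face of the C7 hydroxymethyl group, the upper face.

The route is rejoined at 17.

**Step 5.** The borane may place boron on C1 or attack in part from the upper face, and the C2 borane sits β to the C3 silyloxy group, which it can eliminate. The fallback tethers the reagent to O7 and sets out from 5: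
- 1,1,3,3-Tetramethyldisilazane gives the dimethylsilyl ether F5.
- Pt2[(CH2=CHSiMe2)2O]3 (cat.) effects intramolecular hydrosilylation to the trans-fused oxasilolane F6, with silicon forced onto C2 and hydrogen onto C1 on the lower face.
- Tamao oxidation (H2O2, KF, KHCO3) gives the C7,C2-diol F7.
- Selective silylation of the primary hydroxyl with TBDPSCl returns to the route at 8.

**Step 9.** The risk is loss of a protecting group under aqueous acid, most likely the primary silyl ether, before the diacetal is fully hydrolysed. The fallback sets out from 11. The hydrolysis is run to completion with deliberate loss of the O7 silyl group, to give the C7,C4,C5-triol F8. The primary hydroxyl is then re-silylated selectively (TBDPSCl, imidazole, −20 °C), and the route is rejoined at 12.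

**Step 20.** The cross-conjugated enone 27 may suffer double-bond migration: C10=C11 can move into conjugation, and C7=C14 can move toward C1, which would erase that stereocentre. This can happen during oxidation or handling. The fallback avoids the enone and sets out from 22. Triflate 22 and aldehyde 24 are coupled under catalytic asymmetric Nozaki–Hiyama–Kishi conditions (CrCl2 with a chiral oxazoline–sulfonamide ligand, NiCl2 with 2,9-dimethyl-1,10-phenanthroline, Mn, Cp2ZrCl2, LiCl, MeCN). The ligand enantiomer is chosen by the configuration found for the product. The route is rejoined directly at 28, and no new compound is made on the way (entry F0).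

**Step 23.** The Z-configured acyl group may isomerise to the tiglate under the basic conditions, and the neopentyl-like C3 hydroxyl may acylate slowly, so that the second ester lags behind the first. The fallback builds the double bond on the substrate and sets out from 29. Both hydroxyls are esterified with 2-[bis(2,2,2-trifluoroethoxy)phosphoryl]propanoic acid (dicyclohexylcarbodiimide, 4-(dimethylamino)pyridine) to give the bis(phosphonopropanoate) F9. Still–Gennari olefination with acetaldehyde (KN(SiMe3)2, 18-crown-6, THF, −78 °C) then forms both Z-2-methylbut-2-enoates, and the route is rejoined at 32.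

## Further compounds

F1 | step 12 | C5-deoxy C4 ketone (O7 TBDPS, O2 NAP, O3 TIPS) | CC(C)(C)[Si](OC[C@@H]1CCC(=O)[C@H](O[Si](C(C)C)(C(C)C)C(C)C)[C@@H]1OCc2ccc3ccccc3c2)(c4ccccc4)c5ccccc5
F2 | step 12 | C4 enol triflate (C4=C5) | CC(C)(C)[Si](OC[C@@H]1CC=C(OS(=O)(=O)C(F)(F)F)[C@H](O[Si](C(C)C)(C(C)C)C(C)C)[C@@H]1OCc2ccc3ccccc3c2)(c4ccccc4)c5ccccc5
F3 | step 12 | C4-methyl C4=C5 alkene | CC(C)(C)[Si](OC[C@@H]1CC=C(C)[C@H](O[Si](C(C)C)(C(C)C)C(C)C)[C@@H]1OCc2ccc3ccccc3c2)(c4ccccc4)c5ccccc5
F4 | step 12 | C7 alcohol of the C4-methyl C4=C5 alkene | OC[C@@H]1CC=C(C)[C@H](O[Si](C(C)C)(C(C)C)C(C)C)[C@@H]1OCc2ccc3ccccc3c2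
F5 | step 5 | O7-dimethylsilyl ether of 5 | C[SiH](C)OCC1=C[C@@H](O[Si](C(C)C)(C(C)C)C(C)C)[C@H]2O[C@](C)(OC)[C@@](C)(OC)O[C@@H]2C1
F6 | step 5 | trans-fused oxasilolane (Si on lower face of C2, bridged to O7) | C[Si]1(C)OC[C@H]2[C@H]1[C@@H](O[Si](C(C)C)(C(C)C)C(C)C)[C@H]3O[C@](C)(OC)[C@@](C)(OC)O[C@@H]3C2
F7 | step 5 | C7,C2-diol (C2 hydroxyl on lower face) | OC[C@H]1[C@H](O)[C@@H](O[Si](C(C)C)(C(C)C)C(C)C)[C@H]2O[C@](C)(OC)[C@@](C)(OC)O[C@@H]2C1
F8 | step 9 | C7,C4,C5-triol (O2 NAP, O3 TIPS) | OC[C@@H]1C[C@@H](O)[C@H](O)[C@H](O[Si](C(C)C)(C(C)C)C(C)C)[C@@H]1OCc2ccc3ccccc3c2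
F0 | step 20 | none | none
F9 | step 23 | C3,C8-bis[2-(bis(2,2,2-trifluoroethoxy)phosphoryl)propanoate] of 29 | C=C([C@H](CC=C(C)C)OC(=O)C(C)P(=O)(OCC(F)(F)F)OCC(F)(F)F)[C@@H]1C[C@@H]2O[C@]2(C)[C@H](OC(=O)C(C)P(=O)(OCC(F)(F)F)OCC(F)(F)F)[C@@H]1OCc3ccc4ccccc4c3
A1 | alternative 1 | (2E,6E)-farnesyl diphosphate | CC(C)=CCC/C(C)=C/CC/C(C)=C/COP(O)(=O)OP(O)(O)=O
A2 | alternative 1 | (S)-β-bisabolene | CC1=CC[C@H](CC1)C(=C)CCC=C(C)C
A3 | alternative 2 | 2-bromo-1-ethoxyethyl ether on O2 of the 3-silyloxy-4-methylcyclohexa-4,6-dienol (acetal epimers) | CCOC(CBr)O[C@@H]1C=CC=C(C)[C@@H]1O[Si](C)(C)C(C)(C)C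
A4 | alternative 2 | cis-fused bicyclic ethyl acetal (acetal epimers) | CCOC1C[C@@H]2CC=C(C)[C@H](O[Si](C)(C)C(C)(C)C)[C@@H]2O1
A5 | alternative 3 | (E)-1-(tert-butyldimethylsilyloxy)-2-methylbuta-1,3-diene | C=C/C(C)=C/O[Si](C)(C)C(C)(C)C
A6 | alternative 3 | (5R)-5-[(1R,2S,5R)-menthyloxy]furan-2(5H)-one | O=C1C=C[C@H](O[C@@H]2C[C@H](C)CC[C@H]2C(C)C)O1
A7 | alternative 3 | cis-fused bicyclic lactone acetal | O=C1O[C@@H](O[C@@H]3C[C@H](C)CC[C@H]3C(C)C)[C@@H]2CC=C(C)[C@H](O[Si](C)(C)C(C)(C)C)[C@H]12
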